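**Retrosynthetic overview**
1. The nitrogen ring is closed last: Boc removal and Pictet–Spengler reaction with formaldehyde on an open-chain biaryl carbamate, where only one ring carbon ortho to the side chain is free.
2. Key disconnection: the biaryl bond C5–C1'. Both carbons are nucleophilic by nature (para carbon of a 1-naphthol, ring carbon of a dimethoxyarene). PhI(OAc)2 in HFIP turns the naphthol into a naphthoxenium (vinylogous enolonium) electrophile, so no halide or boron is needed. The free OH directs para and is methylated afterwards.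
3. Arene partner: 3,5-dimethoxyphenyl Grignard reagent plus the cyclic sulfamidate of Boc-L-alaninol; the C3 (S) centre comes from the chiral pool.
4. Naphthol partner: 2-methoxy-4-methylbenzoic acid, then diethylamide, ortho-metalation/allylation and LDA anionic ring closure.
5. Ring order: second naphthalene ring, then biaryl bond, then piperidine ring.

Assumption: the SMILES defines only C3 (S) and leaves the biaryl axis open, so the route fixes C3 and gives the axis as the mixture of atropisomers formed in step 5.

**Route**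

Step 1
Reactants: 1 1-bromo-3,5-dimethoxybenzene; 2 tert-butyl (S)-4-methyl-1,2,3-oxathiazolidine-3-carboxylate 2,2-dioxide
Product: 5 tert-butyl (S)-[1-(3,5-dimethoxyphenyl)propan-2-yl]carbamate, via 3,5-dimethoxyphenylmagnesium bromide 3 (not isolated), via magnesium N-sulfonate salt 4 (not isolated)
Conditions: Mg, cat. I2, THF, 40 °C; then 2, CuI (10 mol%), THF, −30 → 0 °C; then 10% aq. citric acid, rt
Reagents that add atoms: none
Why: Copper-catalysed SN2 opening of the cyclic sulfamidate by the aryl Grignard reagent occurs at the CH2–O carbon only, so the C–N centre from L-alaninol is untouched and becomes the (S) centre of the target, and mild aqueous acid then hydrolyses the N-sulfonate while the Boc group stays.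

Step 2
Reactants: 6 2-methoxy-4-methylbenzoic acid
Product: 8 N,N-diethyl-2-methoxy-4-methylbenzamide, via 2-methoxy-4-methylbenzoyl chloride 7 (not isolated)
Conditions: SOCl2, cat. DMF, toluene, 70 °C; evaporate; Et2NH (2.5 equiv), CH2Cl2, 0 °C → rt
Reagents that add atoms: diethylamine, CCNCC
Why: Acid chloride formation followed by amine acylation gives the tertiary amide that serves as directing group in step 3 and as internal acylating agent in step 4.

Step 3
Reactants: 8 N,N-diethyl-2-methoxy-4-methylbenzamide
Product: 11 N,N-diethyl-2-allyl-6-methoxy-4-methylbenzamide, via 6-lithio benzamide 9 (not isolated), via arylmagnesium bromide 10 (not isolated)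
Conditions: s-BuLi, TMEDA, THF, −78 °C; MgBr2·OEt2, −78 → 0 °C; allyl bromide, 0 °C → rt
Reagents that add atoms: allyl bromide, C=CCBr
Why: Directed ortho-metalation: the diethylamide outranks OMe as directing group and its only free ortho C–H is lithiated kinetically at −78 °C, and transmetalation to magnesium allows clean allylation without proton transfer from the product.

Step 4
Reactants: 11 N,N-diethyl-2-allyl-6-methoxy-4-methylbenzamide
Product: 13 8-methoxy-6-methylnaphthalen-1-ol, via 8-methoxy-6-methylnaphthalen-1(2H)-one 12 (not isolated)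
Conditions: LDA (2.2 equiv), THF, −78 °C → rt; aq. HCl work-up
Reagents that add atoms: none
Why: Anionic benzannulation of an o-allylbenzamide: LDA forms the benzylic allyl anion, its terminal carbon acylates on the amide carbonyl in a 6-ring closure, and loss of diethylamide and enolisation give the 1-naphthol with the substitution pattern fixed by 11.

Step 5
Reactants: 13 8-methoxy-6-methylnaphthalen-1-ol; 5 tert-butyl (S)-[1-(3,5-dimethoxyphenyl)propan-2-yl]carbamate
Product: 15 tert-butyl (S)-[1-[2-(4-hydroxy-5-methoxy-7-methylnaphthalen-1-yl)-3,5-dimethoxyphenyl]propan-2-yl]carbamate, via naphthyloxy(phenyl)iodanyl acetate 14 (not isolated)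
Conditions: PhI(OAc)2 (1.05 equiv, added slowly), 5 (2.5 equiv, excess recovered), (CF3)2CHOH–CH2Cl2 (4:1), −20 → 0 °C
Reagents that add atoms: none
Why: Trivalent-iodine oxidative para cross-coupling of a phenol with an arene (Kita-type, a known reaction class that is untested on this pair): O-ligation to iodine makes the normally nucleophilic para carbon C4 of the naphthol the electrophilic end of a naphthoxenium (vinylogous enolonium) species, the ring carbon of 5 ortho to the side chain and para to OMe attacks it, tautomerisation restores the naphthol, and the axis forms without control as both atropisomers while the C–N centre is not touched.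

Step 6
Reactants: 15 tert-butyl (S)-[1-[2-(4-hydroxy-5-methoxy-7-methylnaphthalen-1-yl)-3,5-dimethoxyphenyl]propan-2-yl]carbamate
Product: 16 tert-butyl (S)-[1-[2-(4,5-dimethoxy-7-methylnaphthalen-1-yl)-3,5-dimethoxyphenyl]propan-2-yl]carbamate
Conditions: MeI, K2CO3, DMF, 40 °C
Reagents that add atoms: iodomethane, CI
Why: Williamson ether synthesis: carbonate deprotonates only the naphthol (the carbamate N–H is far less acidic), so O-methylation is selective.

Step 7
Reactants: 16 tert-butyl (S)-[1-[2-(4,5-dimethoxy-7-methylnaphthalen-1-yl)-3,5-dimethoxyphenyl]propan-2-yl]carbamate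
Product: 19 (S)-5-(4,5-dimethoxy-7-methylnaphthalen-1-yl)-6,8-dimethoxy-3-methyl-1,2,3,4-tetrahydroisoquinoline, via primary ammonium chloride 17 (not isolated), via N-methyleneiminium chloride 18 (not isolated)
Conditions: 4 M HCl in dioxane, rt; evaporate; 37% aq. CH2O, MeOH, 60 °C; aq. NaHCO3 work-up
Reagents that add atoms: formaldehyde, C=O
Why: Boc acidolysis followed by Pictet–Spengler cyclisation: the formaldehyde iminium is attacked by the only free ring carbon ortho to the side chain, which is activated by one ortho and one para OMe, and the C3 centre takes no part and stays (S).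

**Compound list**
1 | 1-bromo-3,5-dimethoxybenzene | COc1cc(Br)cc(OC)c1 | starting material
2 | tert-butyl (S)-4-methyl-1,2,3-oxathiazolidine-3-carboxylate 2,2-dioxide | C[C@H]1COS(=O)(=O)N1C(=O)OC(C)(C)C | starting material
3 | 3,5-dimethoxyphenylmagnesium bromide | COc1cc([Mg]Br)cc(OC)c1 | intermediate
4 | bromomagnesium (S)-N-(tert-butoxycarbonyl)-N-[1-(3,5-dimethoxyphenyl)propan-2-yl]sulfamate | C[C@@H](Cc1cc(OC)cc(OC)c1)N(C(=O)OC(C)(C)C)S(=O)(=O)[O-].[Mg+2].[Br-] | intermediate
5 | tert-butyl (S)-[1-(3,5-dimethoxyphenyl)propan-2-yl]carbamate | C[C@H](NC(=O)OC(C)(C)C)Cc1cc(OC)cc(OC)c1 | intermediate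
6 | 2-methoxy-4-methylbenzoic acid | Cc1ccc(C(=O)O)c(OC)c1 | starting material
7 | 2-methoxy-4-methylbenzoyl chloride | Cc1ccc(C(=O)Cl)c(OC)c1 | intermediate
8 | N,N-diethyl-2-methoxy-4-methylbenzamide | CCN(CC)C(=O)c1ccc(C)cc1OC | intermediate
9 | N,N-diethyl-2-lithio-6-methoxy-4-methylbenzamide | CCN(CC)C(=O)c1c([Li])cc(C)cc1OC | intermediate
10 | [2-(diethylcarbamoyl)-3-methoxy-5-methylphenyl]magnesium bromide | CCN(CC)C(=O)c1c([Mg]Br)cc(C)cc1OC | intermediate
11 | N,N-diethyl-2-allyl-6-methoxy-4-methylbenzamide | C=CCc1cc(C)cc(OC)c1C(=O)N(CC)CC | intermediate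
12 | 8-methoxy-6-methylnaphthalen-1(2H)-one | O=C1CC=Cc2cc(C)cc(OC)c21 | intermediate
13 | 8-methoxy-6-methylnaphthalen-1-ol | COc1cc(C)cc2cccc(O)c12 | intermediate
14 | acetoxy(8-methoxy-6-methylnaphthalen-1-yloxy)(phenyl)-λ3-iodane | CC(=O)OI(c1ccccc1)Oc1cccc2cc(C)cc(OC)c12 | intermediate
15 | tert-butyl (S)-[1-[2-(4-hydroxy-5-methoxy-7-methylnaphthalen-1-yl)-3,5-dimethoxyphenyl]propan-2-yl]carbamate (both atropisomers) | C[C@H](NC(=O)OC(C)(C)C)Cc1cc(OC)cc(OC)c1-c1ccc(O)c2c(OC)cc(C)cc12 | intermediate
16 | tert-butyl (S)-[1-[2-(4,5-dimethoxy-7-methylnaphthalen-1-yl)-3,5-dimethoxyphenyl]propan-2-yl]carbamate | C[C@H](NC(=O)OC(C)(C)C)Cc1cc(OC)cc(OC)c1-c1ccc(OC)c2c(OC)cc(C)cc12 | intermediate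
17 | (S)-1-[2-(4,5-dimethoxy-7-methylnaphthalen-1-yl)-3,5-dimethoxyphenyl]propan-2-aminium chloride | C[C@H]([NH3+])Cc1cc(OC)cc(OC)c1-c1ccc(OC)c2c(OC)cc(C)cc12.[Cl-] | intermediate
18 | (S)-N-methylidene-1-[2-(4,5-dimethoxy-7-methylnaphthalen-1-yl)-3,5-dimethoxyphenyl]propan-2-aminium chloride | C[C@H]([NH+]=C)Cc1cc(OC)cc(OC)c1-c1ccc(OC)c2c(OC)cc(C)cc12.[Cl-] | intermediate
19 | (S)-5-(4,5-dimethoxy-7-methylnaphthalen-1-yl)-6,8-dimethoxy-3-methyl-1,2,3,4-tetrahydroisoquinoline (CNP0236045.1) | COc1cc(OC)c(-c2ccc(OC)c3c(OC)cc(C)cc23)c2c1CN[C@@H](C)C2 | target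

**Count**
Total steps: 7. Longest linear sequence: 6 (steps 2, 3, 4, 5, 6, 7 from compound 6).

**Three steps most likely to fail**

Step 5 is the most likely to fail. The naphthol can couple with itself, the product can be oxidised further to a quinol or quinone, attack can go ortho on the naphthol, and 5 can react through the carbon between its two OMe groups. The bond formed is also tri-ortho-substituted. The fallback sets out from 13 and 5 and comes back at 16, replacing the oxidative coupling by a palladium cross-coupling of two prefunctionalised partners. NBS in MeCN at −20 °C brominates 13 para to the hydroxyl to give 4-bromo-8-methoxy-6-methylnaphthalen-1-ol F1. MeI and K2CO3 in DMF give 1-bromo-4,5-dimethoxy-7-methylnaphthalene F2. Miyaura borylation (B2pin2, Pd(dppf)Cl2, KOAc, dioxane, 90 °C) gives 2-(4,5-dimethoxy-7-methylnaphthalen-1-yl)-4,4,5,5-tetramethyl-1,3,2-dioxaborolane F3. In parallel, NBS in MeCN at 0 °C brominates 5 ortho to the side chain to give tert-butyl (S)-[1-(2-bromo-3,5-dimethoxyphenyl)propan-2-yl]carbamate F4. Suzuki–Miyaura coupling of F3 with F4 (Pd(OAc)2, SPhos, K3PO4, toluene–H2O, 100 °C) gives 16, so step 6 is no longer needed.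

Step 7 is the second risk. Formaldehyde can hydroxymethylate the electron-rich dimethoxynaphthalene, and the tert-butyl cation from the Boc group can alkylate it. The fallback sets out from 16 and comes back at 19, closing the ring by Bischler–Napieralski cyclisation and reduction instead of with formaldehyde. HCl in dioxane gives 17, and ethyl formate with Et3N at reflux gives (S)-N-[1-[2-(4,5-dimethoxy-7-methylnaphthalen-1-yl)-3,5-dimethoxyphenyl]propan-2-yl]formamide F5. POCl3 in MeCN at 80 °C cyclises it to (S)-5-(4,5-dimethoxy-7-methylnaphthalen-1-yl)-6,8-dimethoxy-3-methyl-3,4-dihydroisoquinoline F6. NaBH4 in MeOH at 0 °C reduces the C=N bond to give 19; C3 is not touched.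

Step 3 is the third risk. Lithiation can compete next to the OMe group or at the benzylic methyl, and the allylated product can quench the aryl anion. The fallback sets out from 6 and comes back at 11, replacing the ortho-metalation by a carboxylate-directed catalytic C–H allylation. [RuCl2(p-cymene)]2 with K3PO4 and allyl acetate in MeCN at 50 °C allylates the only free ortho C–H of 6 to give 2-allyl-6-methoxy-4-methylbenzoic acid F7. SOCl2 in toluene at 70 °C gives 2-allyl-6-methoxy-4-methylbenzoyl chloride F8, and Et2NH in CH2Cl2 at 0 °C gives 11, so step 2 is no longer needed.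

**Further compounds**
F1 | step 5 | 4-bromo-8-methoxy-6-methylnaphthalen-1-ol | COc1cc(C)cc2c(Br)ccc(O)c12
F2 | step 5 | 1-bromo-4,5-dimethoxy-7-methylnaphthalene | COc1cc(C)cc2c(Br)ccc(OC)c12
F3 | step 5 | 2-(4,5-dimethoxy-7-methylnaphthalen-1-yl)-4,4,5,5-tetramethyl-1,3,2-dioxaborolane | COc1cc(C)cc2c(B3OC(C)(C)C(C)(C)O3)ccc(OC)c12
F4 | step 5 | tert-butyl (S)-[1-(2-bromo-3,5-dimethoxyphenyl)propan-2-yl]carbamate | C[C@H](NC(=O)OC(C)(C)C)Cc1cc(OC)cc(OC)c1Br
F5 | step 7 | (S)-N-[1-[2-(4,5-dimethoxy-7-methylnaphthalen-1-yl)-3,5-dimethoxyphenyl]propan-2-yl]formamide | C[C@H](NC=O)Cc1cc(OC)cc(OC)c1-c1ccc(OC)c2c(OC)cc(C)cc12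
F6 | step 7 | (S)-5-(4,5-dimethoxy-7-methylnaphthalen-1-yl)-6,8-dimethoxy-3-methyl-3,4-dihydroisoquinoline | COc1cc(OC)c(-c2ccc(OC)c3c(OC)cc(C)cc23)c2c1C=N[C@@H](C)C2
F7 | step 3 | 2-allyl-6-methoxy-4-methylbenzoic acid | C=CCc1cc(C)cc(OC)c1C(=O)O
F8 | step 3 | 2-allyl-6-methoxy-4-methylbenzoyl chloride | C=CCc1cc(C)cc(OC)c1C(=O)Cl
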